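2.64 M d⁻¹: that is the number to hold. Solid substrate left Monday's run at this steady rate, read between 0.0833 d and 0.250 d. Friday's run, at higher [reagent], reads 2.67 M d⁻¹, the same within scatter. So treat it as a zero-order feed.

all flasks: solid substrate 0.83 M
- Monday's: reagent 1.3 M; run made earlier
- Friday's: reagent 2 M; run made earlier
- flask: reagent 0.913 M; time 4.0 d

- Monday's (time / d: target / %, solid substrate / %): 0.0833: 19.7, 72.3; 0.125: 30.6, 59.5; 0.250: 58.8, 19.3; 0.417: 63.5, 0; 0.833: 43.6, 0.1; 1.25: 27.1, 0.1; 2.50: 0.3, 0.2
- Friday's (time / d: target / %, solid substrate / %): 0.0833: 24.1, 72.7; 0.125: 37.1, 57.9; 0.250: 72.4, 19.0; 0.417: 86.4, 0.1; 0.833: 75.4, 0; 1.25: 66.7, 0.2; 2.50: 43.8, 0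

(standard deviation of a reading: 0.5 percentage points)

- in percentages every species weighs as the solid substrate in it: one side product counts as two
- for target the solid product is counted in
- as a solid, counted per litre of solution: solid substrate, solid product
- the numbers in the tables scatter with a standard deviation of 0.5 percentage points
- on the list of suspects stand: solid substrate <-> dissolved substrate; dissolved substrate + reagent <-> target; 2 dissolved substrate -> side product; solid product <-> target
- at the start none of the solid substrate is in solution

- the best time, 4.0 d at the latest, for target
- the amount of target, in percent of the solid substrate charged, at that time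

Charge over feed gives 0.315 d, the clearing time. Set against it the fall time, Monday's peak reading over its loss rate once the solid is at 0%: 1.33 d. Clearing takes a quarter of that. So I expect target to climb while the feed lasts and to fall after it. Friday's fall time is longer, 3.27 d. So expect a shorter one in the flask, which has less reagent than Monday's. My reckoning puts the flask's best at the clearing time; it gives no height.

The forecast said 0.31 d and 51%, “peaking near 50% as the solid runs out”.

The flask gives 0.326 d and 48.5%; that time lies 0.0110 d after the clearing time.

    solid substrate ⇌ dissolved substrate, rate k1*(cs1 - [dissolved substrate]) while solid is left; crystals form when [dissolved substrate] > cs1 (solubility = 0.270 M, k = 0.00740 min⁻¹)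
    dissolved substrate + reagent ⇌ target (K = 1.40 L mol⁻¹, k = 0.410 L mol⁻¹ min⁻¹)
    2 dissolved substrate → side product (k = 0.440 L mol⁻¹ min⁻¹)
    solid product ⇌ target, rate k4*(cs4 - [target]) while solid is left; crystals form when [target] > cs4 (solubility = 24.0 mM, k = 0.430 min⁻¹)

In the flask, dissolving had half its turnover done by 0.160 d. At 0.326 d the solid substrate stood at 0%, target at 48.5% (solid product 45.5% counted in) and side product at 47.4%. Target then fell to 0.246% at 2.00 d, while side product reached 99.6%.

In the neighbour charged with 0.21 M, the same feed gives a clearing time of 0.0796 d, a quarter of the flask's. Its computed best is 60.7%.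

The runs were computed with constants of no real substance, noise included.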